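Target is reckoned here as the end of a two-step chain, from substrate through a waiting pool to target, so at fixed conversion a factor on the rate of making target equals a factor on the pool.

| setting | dusk | dawn | midnight | flask |
|---|---|---|---|---|
| substrate | 0.40 M | 0.40 M | 0.40 M | 0.40 M |
| coupling partner | 1.2 equiv | 1.2 equiv | 1.2 equiv | 1.20 equiv |
| free catalyst | 0.5 mol% | 0.5 mol% | 0.75 mol% | 0.5 mol% |
| second catalyst | 3 mol% | 6.8 mol% | 4.5 mol% | 4.5 mol% |
| impurity | 1.2 mM | 1.2 mM | 1.2 mM | 1.2 mM |
| remark | run made earlier | run made earlier | run made earlier |  |

| run | time / min | target / % |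
|---|---|---|
| dusk | 0.250 | 30.6 |
| dusk | 0.833 | 82.2 |
| dusk | 1.33 | 94.5 |
| dusk | 2.00 | 98.5 |
| dusk | 3.00 | 99.6 |
| dawn | 0.250 | 45.1 |
| dawn | 0.417 | 68.3 |
| dawn | 0.833 | 90.5 |
| dawn | 1.50 | 98.3 |
| dawn | 3.00 | 100.1 |
| midnight | 0.667 | 90.5 |
| midnight | 1.33 | 98.4 |
| midnight | 2.00 | 100.2 |
| midnight | 2.50 | 99.9 |
| midnight | 3.00 | 100.1 |

(each reading ± 0.5 percentage points)

1. factor on the rate of making target when 20% of the substrate are converted if free catalyst is charged twice over
2. factor on the rate when 20% of the substrate are converted if free catalyst is charged at 5 mol% instead

- "the catalyst" is free catalyst with its forms; second catalyst is a second catalyst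
- what has left substrate counts as converted, also if it is not yet product

1. Coupling partner is charged equally in the compared flasks, at 1.20 equiv, so this reckoning leaves it out.

2. The impurity matters much: c(impurity) is 1.2 mM against 2.00 mM of free catalyst. If it removes free catalyst one for one, the working catalyst is 0.800 mM. A double charge then multiplies working catalyst by 3.50, and 5 mol% by 23.5.

3. The ratio r of the second step's constant to the first's enters both factors. The late slopes of ln(unreacted) read 2.36 /min in dusk and 2.90 /min in dawn. Each inverse slope is taken as the sum of two step times, the second inverse to second catalyst. This gives a pseudo-first-order first step of 3.53 /min and, at 4.5 mol%, a second step of 10.8 /min, so r is 3.05.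

4. With S = 80.0%, the pool is (S − S^r)/(r − 1), here 14.3% of the substrate charged. The ceiling factor, the rate factor reached when the whole converted 20% waits in the pool, is 1.40.

5. Dividing r by the catalyst factors gives 1.26 for the double charge and 1.38 for 5 mol%.

The forecast, taking the first step as “roughly proportional to free catalyst”, gives 1.4 and 1.9, against 1.26 and 1.38 here.

The flask gives 1.16 and 1.20.

    substrate + free catalyst ⇌ free catalyst + open intermediate (K = 3.10, k = 79.2 /M/s)
    second catalyst + open intermediate ⇌ catalyst intermediate (K = 0.570 /M, k = 7.99 /M/s)
    coupling partner + catalyst intermediate → second catalyst + target (k = 349 /M/s)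
    free catalyst + impurity → spent catalyst (k = 1490 /M/s)

Both factors stand below the ceiling of 1.40, and the 5 mol% factor is lower than the 1.38 reckoned above. In the flask at 0.187 min, open intermediate is made at 0.917 of the rate at which it is used up, each step taken net. At 0.250 min the flask holds 21.2% open intermediate beside 40.9% substrate and 37.9% target.

The numbers in the tables come from a simulation for substances that don't exist; noise was put on by code.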